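## Retrosynthetic overview

- The target is the 3α,9α-bis[(Z)-hex-2-enoate] of a 7α-isopropenyl-eremophilane-3α,8α,9α-triol. The esters are put on last from hex-2-ynoic acid (esterification, then semihydrogenation); the C7 isopropenyl comes from Pd-catalysed alkenylation of a C8 ketone enolate, and 8α-OH is restored by equatorial hydride delivery.
- The strategy rests on C8 and C9 of ring B (C5–C10): adjacent cis carbinol carbons that are both electrophilic when written as aldehydes. A reductive SmI2 pinacol coupling joins C8 to C9 and closes ring B onto a finished ring A (C1–C5, C10).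
- The ring-A dialdehyde (C9 formyl on C10, C6–C8 3-oxopropyl chain on C5) comes from Hagemann's ester: methylation at C4, Sakurai allylation at C5 trans to the ester, thermodynamic reduction at C3, lipase resolution.
- Ring order: ring A is bought with Hagemann's ester; ring B is formed in step 10.

Key step: step 10

Remark: numbering follows the eremophilane skeleton; α is the face of H-10 and β the face of the C5 methyl. Compounds 1, 2, 4, 5 and 6 are racemates, and 4–6 are drawn as the enantiomer that is carried on. TBS = tert-butyldimethylsilyl; DMP = Dess–Martin periodinane.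

## Route

Step 1
Reactants: 1 Hagemann's ester (ethyl 2-methyl-4-oxocyclohex-2-ene-1-carboxylate, racemic)
Product: 2 ethyl 2,3-dimethyl-4-oxocyclohex-2-ene-1-carboxylate (racemic)
Conditions: KOt-Bu, t-BuOH, rt; then MeI, reflux
Reagents that add atoms: iodomethane, CI
Why: Deprotonation at C1 gives the extended dienolate of the vinylogous β-keto ester, which is C-methylated at the carbon α to the ketone (classical Hagemann's ester alkylation) and returns to the conjugated enone.

Step 2
Reactants: 2 ethyl 2,3-dimethyl-4-oxocyclohex-2-ene-1-carboxylate; 3 allyltrimethylsilane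
Product: 5 ethyl (1R*,2R*,3R*)-2,3-dimethyl-4-oxo-2-(prop-2-en-1-yl)cyclohexane-1-carboxylate (racemic; allyl trans to the ester, the two methyls cis), via trichlorotitanium enolate 4 (not isolated)
Conditions: TiCl4, CH2Cl2, −78 → −40 °C; H2O; then cat. DBU, CH2Cl2, rt
Reagents that add atoms: none
Why: Hosomi–Sakurai conjugate allylation in which the TiCl4-activated enone is attacked axially at the β-carbon (future C5) anti to the pseudoaxial ester on the neighbouring carbon, so the allyl group should end trans to CO2Et, while axial protonation of enolate 4, backed by DBU equilibration, should place the C4 methyl equatorial and cis to the C5 methyl.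

Step 3
Reactants: 5 keto ester
Product: 6 ethyl (1R*,2R*,3R*,4R*)-4-hydroxy-2,3-dimethyl-2-(prop-2-en-1-yl)cyclohexane-1-carboxylate (racemic; equatorial 3α-OH in target numbering)
Conditions: SmI2, H2O, THF, 0 °C → rt
Reagents that add atoms: none
Why: Ketyl (single-electron) reduction by SmI2/H2O, which leaves the ester alone, should deliver the more stable equatorial alcohol because an axial hydroxyl would be 1,3-diaxial to the C5 methyl.

Step 4
Reactants: 6 racemic alcohol
Product: 7 ethyl (1R,2R,3R,4R)-4-acetoxy-2,3-dimethyl-2-(prop-2-en-1-yl)cyclohexane-1-carboxylate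
Conditions: Burkholderia cepacia lipase (Amano PS), vinyl acetate, t-BuOMe, 35 °C, stopped near half conversion; chromatography
Reagents that add atoms: vinyl acetate, C=COC(C)=O
Why: Lipase kinetic resolution by irreversible transesterification, in which the Kazlauskas rule predicts acetylation of the (R)-carbinol (large group = the branched C4 side), so the wanted enantiomer is expected as the acetate and the unreacted (1S,2S,3S,4S)-alcohol is removed.

Step 5
Reactants: 7 acetate
Product: 8 ethyl (1R,2R,3R,4R)-4-hydroxy-2,3-dimethyl-2-(prop-2-en-1-yl)cyclohexane-1-carboxylate (single enantiomer)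
Conditions: K2CO3, EtOH, rt
Reagents that add atoms: none
Why: Base-catalysed transesterification removes the secondary acetate, ethanol as solvent keeps the ethyl ester unchanged, and the non-activated ester α-centre (C10) is not enolised by carbonate.

Step 6
Reactants: 8 alcohol
Product: 9 ethyl (1R,2R,3R,4R)-4-(tert-butyldimethylsilyloxy)-2,3-dimethyl-2-(prop-2-en-1-yl)cyclohexane-1-carboxylate
Conditions: TBSOTf, 2,6-lutidine, CH2Cl2, 0 °C
Reagents that add atoms: tert-butyldimethylsilyl trifluoromethanesulfonate, CC(C)(C)[Si](C)(C)OS(=O)(=O)C(F)(F)F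
Why: Silyl triflate silylation is the standard way to protect a hindered secondary alcohol flanked by a branched carbon.

Step 7
Reactants: 9 silyl ether ester
Product: 10 [(1R,2S,3R,4R)-4-(tert-butyldimethylsilyloxy)-2,3-dimethyl-2-(prop-2-en-1-yl)cyclohexyl]methanol
Conditions: LiAlH4, THF, 0 °C
Reagents that add atoms: none
Why: Hydride reduction of the ester to the primary alcohol (C9) without touching the silyl ether, the alkene or any stereocentre.

Step 8
Reactants: 10 alkenol
Product: 12 ring-A diol (C10 CH2OH β, C5 3-hydroxypropyl α and CH3 β, C4 CH3 β, C3 OTBS α), via bis(9-BBN) adduct 11 (not isolated)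
Conditions: 9-BBN (2.5 equiv), THF, 0 °C → rt; then NaOH, H2O2, 0 °C → rt
Reagents that add atoms: hydrogen peroxide, OO
Why: Anti-Markovnikov hydroboration–oxidation of the terminal alkene with 9-BBN places the hydroxyl on C8; the free hydroxyl only consumes one equivalent of borane as a borinate that is cleaved in the oxidative work-up.

Step 9
Reactants: 12 diol
Product: 13 ring-A dialdehyde (C9 formyl on C10, 3-oxopropyl chain C6–C8 on C5, 3α-OTBS, 4β- and 5β-methyl)
Conditions: DMP, NaHCO3, CH2Cl2, 0 °C → rt
Reagents that add atoms: none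
Why: Buffered Dess–Martin oxidation converts both primary alcohols to aldehydes under non-basic conditions, so the C10 formyl stereocentre is not epimerised.

Step 10
Reactants: 13 dialdehyde
Product: 15 trans-decalin diol (3α-OTBS, 4β-CH3, 5β-CH3, 8α-OH axial, 9α-OH equatorial, 10α-H), via bis(diiodosamarium) diolate 14 (not isolated)
Conditions: SmI2 (0.1 M in THF, 2.5–3 equiv), THF, high dilution, −78 °C → rt; aq. NaHCO3
Reagents that add atoms: none
Why: SmI2 (divalent samarium) transfers one electron to each formyl group, the unhindered C8 one first, and the C8 ketyl adds to the samarium-bound C9 carbonyl (or the two ketyls combine) to form C8–C9 as diolate 14, which is hydrolysed on work-up; the closest known reaction type is the SmI2 intramolecular pinacol cyclisation of 1,6-dialdehydes to cis-cyclohexane-1,2-diols. Ring B closes in a 6-exo ketyl–carbonyl mode through a chair transition state fused trans to ring A, because both tethers (C9 on C10 and C6 on C5) are equatorial on ring A. The cis relationship of the two new stereocentres is imposed by the trivalent samarium that bridges both oxygens in the transition state. Of the two cis pairs the α,α pair should form, since a β oxygen at C9 would be axial and 1,3-diaxial to the C5 methyl; O9 therefore sits equatorial (α) and O8 has to be axial (α). The step needs coupling to win over simple reduction of the aldehydes and over intermolecular coupling, which the fast six-membered closure of the pre-organised trans-diequatorial dialdehyde, high dilution and the absence of a strong proton donor are meant to secure.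

Step 11
Reactants: 15 diol
Product: 17 9α-silyl ether (3α,9α-bis-OTBS, free axial 8α-OH), via dibutylstannylene acetal 16 (not isolated)
Conditions: Bu2SnO, toluene, reflux (−H2O); then TBSCl, THF, rt
Reagents that add atoms: tert-butyldimethylsilyl chloride, CC(C)(C)[Si](C)(C)Cl
Why: Tin-mediated regioselective O-functionalisation, in which the equatorial oxygen of the stannylene acetal of an axial/equatorial cis-diol is the nucleophilic one, so TBSCl should silylate O9 and leave the axial O8–H.

Step 12
Reactants: 17 mono-alcohol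
Product: 18 C8 ketone (3α,9α-bis-OTBS)
Conditions: DMP, NaHCO3, CH2Cl2, rt
Reagents that add atoms: none
Why: Dess–Martin oxidation of the axial secondary alcohol under buffered conditions leaves both silyl ethers intact, and the equatorial C9 silyloxy group is in any case the thermodynamic epimer.

Step 13
Reactants: 18 ketone; 19 2-bromopropene
Product: 21 7α-isopropenyl C8 ketone (3α,9α-bis-OTBS), via lithium enolate 20 (not isolated)
Conditions: LiN(SiMe3)2 (2.2 equiv), toluene/THF, −78 → 0 °C; then Pd(OAc)2 (5 mol %), P(t-Bu)3 (10 mol %), 2-bromopropene, rt; AcOH, −78 °C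
Reagents that add atoms: none
Why: Pd-catalysed α-alkenylation of a ketone enolate: kinetic deprotonation at the unhindered C7 methylene rather than the silyloxy-bearing C9, oxidative addition of the alkenyl bromide to zerovalent palladium, transmetalation and C–C reductive elimination, with cold α-protonation keeping the double bond out of conjugation and the epimerisable C7 centre settling with the isopropenyl group equatorial (α), away from the axial C5 methyl.

Step 14
Reactants: 21 isopropenyl ketone
Product: 22 8α-alcohol (7α-isopropenyl, 3α,9α-bis-OTBS)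
Conditions: LiBH(s-Bu)3, THF, −78 °C
Reagents that add atoms: none
Why: The bulky trialkylborohydride attacks the C8 carbonyl along the equatorial trajectory (β face), giving the axial 8α-alcohol cis to both equatorial neighbours.

Step 15
Reactants: 22 bis-silyl ether
Product: 23 triol (7α-isopropenyl, 3α-OH, 8α-OH, 9α-OH)
Conditions: tetrabutylammonium fluoride, THF, rt → 45 °C
Reagents that add atoms: none
Why: Fluoride cleaves both secondary TBS ethers; the isolated alkene and the carbinol centres are inert.

Step 16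
Reactants: 23 triol; 24 hex-2-ynoic acid
Product: 25 3α,9α-bis(hex-2-ynoate) with free 8α-OH
Conditions: 24 (2.3 equiv), DCC, DMAP (cat.), CH2Cl2, −20 → 0 °C
Reagents that add atoms: none
Why: Steglich esterification should acylate the two equatorial hydroxyls and spare the axial C8 hydroxyl, which is flanked by the isopropenyl-bearing C7 and the oxygenated C9; the ynoate is used so that the Z geometry is set only afterwards.

Step 17
Reactants: 25 bis-ynoate
Product: 26 target, 3α,9α-bis[(Z)-hex-2-enoyloxy]-7α-isopropenyl-4β,5β-dimethyl-trans-decalin-8α-ol (CNP0420276.1)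
Conditions: H2 (1 atm), Pd/CaCO3 poisoned with Pb(OAc)2, quinoline, EtOAc, rt, stopped after 2 equiv H2
Reagents that add atoms: none
Why: Lindlar syn-semihydrogenation of each conjugated alkyne gives the (Z)-enoate, and the poisoned catalyst should leave the 1,1-disubstituted isopropenyl alkene untouched.

## Compound list

1 | Hagemann's ester, ethyl 2-methyl-4-oxocyclohex-2-ene-1-carboxylate (racemic) | CCOC(=O)C1CCC(=O)C=C1C | starting material
2 | ethyl 2,3-dimethyl-4-oxocyclohex-2-ene-1-carboxylate (racemic) | CCOC(=O)C1CCC(=O)C(C)=C1C | intermediate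
3 | allyltrimethylsilane | C=CC[Si](C)(C)C | starting material
4 | trichlorotitanium enolate of 5 (racemic) | C=CC[C@]1(C)C(C)=C(O[Ti](Cl)(Cl)Cl)CC[C@H]1C(=O)OCC | intermediate (not isolated)
5 | ethyl (1R*,2R*,3R*)-2,3-dimethyl-4-oxo-2-(prop-2-en-1-yl)cyclohexane-1-carboxylate (racemic) | C=CC[C@]1(C)[C@@H](C)C(=O)CC[C@H]1C(=O)OCC | intermediate
6 | ethyl (1R*,2R*,3R*,4R*)-4-hydroxy-2,3-dimethyl-2-(prop-2-en-1-yl)cyclohexane-1-carboxylate (racemic) | C=CC[C@]1(C)[C@@H](C)[C@H](O)CC[C@H]1C(=O)OCC | intermediate
7 | ethyl (1R,2R,3R,4R)-4-acetoxy-2,3-dimethyl-2-(prop-2-en-1-yl)cyclohexane-1-carboxylate | C=CC[C@]1(C)[C@@H](C)[C@H](OC(C)=O)CC[C@H]1C(=O)OCC | intermediate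
8 | ethyl (1R,2R,3R,4R)-4-hydroxy-2,3-dimethyl-2-(prop-2-en-1-yl)cyclohexane-1-carboxylate (single enantiomer) | C=CC[C@]1(C)[C@@H](C)[C@H](O)CC[C@H]1C(=O)OCC | intermediate
9 | ethyl (1R,2R,3R,4R)-4-(tert-butyldimethylsilyloxy)-2,3-dimethyl-2-(prop-2-en-1-yl)cyclohexane-1-carboxylate | C=CC[C@]1(C)[C@@H](C)[C@H](O[Si](C)(C)C(C)(C)C)CC[C@H]1C(=O)OCC | intermediate
10 | [(1R,2S,3R,4R)-4-(tert-butyldimethylsilyloxy)-2,3-dimethyl-2-(prop-2-en-1-yl)cyclohexyl]methanol | C=CC[C@]1(C)[C@@H](C)[C@H](O[Si](C)(C)C(C)(C)C)CC[C@H]1CO | intermediate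
11 | bis(9-BBN) adduct of 10 (C8 alkylborane, C9 O-borinate) | B1(C2CCCC1CCC2)CCC[C@]1(C)[C@@H](C)[C@H](O[Si](C)(C)C(C)(C)C)CC[C@H]1COB1C2CCCC1CCC2 | intermediate (not isolated)
12 | ring-A diol (C10 CH2OH, C5 3-hydroxypropyl, 3α-OTBS) | OCCC[C@]1(C)[C@@H](C)[C@H](O[Si](C)(C)C(C)(C)C)CC[C@H]1CO | intermediate
13 | ring-A dialdehyde (C9 formyl on C10, 3-oxopropyl on C5, 3α-OTBS) | O=CCC[C@]1(C)[C@@H](C)[C@H](O[Si](C)(C)C(C)(C)C)CC[C@H]1C=O | intermediate
14 | bis(diiodosamarium) 8α,9α-diolate | C1C[C@]2(C)[C@@H](C)[C@H](O[Si](C)(C)C(C)(C)C)CC[C@H]2[C@H](O[Sm](I)I)[C@@H]1O[Sm](I)I | intermediate (not isolated)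
15 | trans-decalin 8α,9α-diol, 3α-OTBS, 4β,5β-dimethyl | C1C[C@]2(C)[C@@H](C)[C@H](O[Si](C)(C)C(C)(C)C)CC[C@H]2[C@H](O)[C@@H]1O | intermediate
16 | 8,9-O-dibutylstannylene acetal of 15 | C1C[C@]2(C)[C@@H](C)[C@H](O[Si](C)(C)C(C)(C)C)CC[C@H]2[C@H](O[Sn]3(CCCC)CCCC)[C@@H]1O3 | intermediate (not isolated)
17 | 3α,9α-bis-OTBS trans-decalin-8α-ol | C1C[C@]2(C)[C@@H](C)[C@H](O[Si](C)(C)C(C)(C)C)CC[C@H]2[C@H](O[Si](C)(C)C(C)(C)C)[C@@H]1O | intermediate
18 | 3α,9α-bis-OTBS trans-decalin-8-one | C1C[C@]2(C)[C@@H](C)[C@H](O[Si](C)(C)C(C)(C)C)CC[C@H]2[C@H](O[Si](C)(C)C(C)(C)C)C1=O | intermediate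
19 | 2-bromopropene | CC(Br)=C | starting material
20 | lithium C7–C8 enolate of 18 | [Li]OC1=CC[C@]2(C)[C@@H](C)[C@H](O[Si](C)(C)C(C)(C)C)CC[C@H]2[C@@H]1O[Si](C)(C)C(C)(C)C | intermediate (not isolated)
21 | 7α-isopropenyl-3α,9α-bis-OTBS trans-decalin-8-one | C=C(C)[C@@H]1C[C@]2(C)[C@@H](C)[C@H](O[Si](C)(C)C(C)(C)C)CC[C@H]2[C@H](O[Si](C)(C)C(C)(C)C)C1=O | intermediate
22 | 7α-isopropenyl-3α,9α-bis-OTBS trans-decalin-8α-ol | C=C(C)[C@@H]1C[C@]2(C)[C@@H](C)[C@H](O[Si](C)(C)C(C)(C)C)CC[C@H]2[C@H](O[Si](C)(C)C(C)(C)C)[C@@H]1O | intermediate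
23 | 7α-isopropenyl-4β,5β-dimethyl-trans-decalin-3α,8α,9α-triol | C=C(C)[C@@H]1C[C@]2(C)[C@@H](C)[C@H](O)CC[C@H]2[C@H](O)[C@@H]1O | intermediate
24 | hex-2-ynoic acid | CCCC#CC(=O)O | starting material
25 | 3α,9α-bis(hex-2-ynoate) of triol 23 | C=C(C)[C@@H]1C[C@]2(C)[C@@H](C)[C@H](OC(=O)C#CCCC)CC[C@H]2[C@H](OC(=O)C#CCCC)[C@@H]1O | intermediate
26 | CNP0420276.1, 3α,9α-bis[(Z)-hex-2-enoate] of triol 23 | C=C(C)[C@@H]1C[C@]2(C)[C@@H](C)[C@H](OC(=O)/C=C\CCC)CC[C@H]2[C@H](OC(=O)/C=C\CCC)[C@@H]1O | target

## Step count and risks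

Total step count: 17. Longest linear sequence: 17 steps (1 → 26).

Steps most likely to fail:

1. Step 13 (Pd enolate alkenylation). The enolate may equilibrate towards C9, the new double bond may migrate into conjugation under the basic conditions, or the coupling may stall at the hindered enolate.
   Fallback, setting out from ketone 18: LiN(SiMe3)2 and Me3SiCl give the trimethylsilyl enol ether F2. Saegusa–Ito oxidation (Pd(OAc)2, MeCN) gives the C6–C7 enone F3. I2/pyridine gives the α-iodoenone F4. Suzuki–Miyaura coupling with isopropenylboronic acid pinacol ester (Pd(PPh3)4, K3PO4, dioxane/H2O) gives the 7-isopropenyl dienone F5. Conjugate reduction with [(Ph3P)CuH]6 and protonation of the resulting enolate returns to the route at ketone 21.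

2. Step 10 (pinacol closure). The aldehydes may be reduced to alcohols before coupling, coupling may occur between molecules, or the cis/trans and α/β selectivity of the diol may be poor.
   Fallback, setting out from dialdehyde 13: intramolecular McMurry coupling with low-valent titanium (TiCl3(DME)1.5, Zn–Cu couple, DME, reflux, slow addition) forms the same C8–C9 bond as the C8–C9 octalin F1. Dihydroxylation with OsO4 (cat.) and N-methylmorpholine N-oxide from the α face, opposite the axial C5 methyl, returns to the route at diol 15.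

3. Step 16 (bis-esterification). Discrimination between the equatorial O9 and the axial O8 may be incomplete (acylation at O8 or acyl migration), or DMAP may isomerise the activated ynoate.
   Fallback, setting out from triol 23: Bu2SnO (toluene, reflux) gives the 8,9-O-dibutylstannylene acetal F6. Hex-2-ynoyl chloride F7 (from 24 with oxalyl chloride and cat. DMF) acylates the tin-activated equatorial O9 to give the 9-mono(hex-2-ynoate) F8. A second esterification with 24 (1.1 equiv, DCC, cat. DMAP) at the unhindered C3 hydroxyl returns to the route at bis-ynoate 25.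

## Further compounds

F1 | step 10 | 3α-OTBS-4β,5β-dimethyl-trans-octal-8-ene (C8–C9 alkene) | C1C[C@]2(C)[C@@H](C)[C@H](O[Si](C)(C)C(C)(C)C)CC[C@H]2C=C1
F2 | step 13 | trimethylsilyl enol ether (C7–C8) of 18 | C[Si](C)(C)OC1=CC[C@]2(C)[C@@H](C)[C@H](O[Si](C)(C)C(C)(C)C)CC[C@H]2[C@@H]1O[Si](C)(C)C(C)(C)C
F3 | step 13 | 3α,9α-bis-OTBS C6–C7 en-8-one | O=C1C=C[C@]2(C)[C@@H](C)[C@H](O[Si](C)(C)C(C)(C)C)CC[C@H]2[C@@H]1O[Si](C)(C)C(C)(C)C
F4 | step 13 | 7-iodo C6–C7 en-8-one | O=C1C(I)=C[C@]2(C)[C@@H](C)[C@H](O[Si](C)(C)C(C)(C)C)CC[C@H]2[C@@H]1O[Si](C)(C)C(C)(C)C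
F5 | step 13 | 7-isopropenyl C6–C7 en-8-one | O=C1C(C(C)=C)=C[C@]2(C)[C@@H](C)[C@H](O[Si](C)(C)C(C)(C)C)CC[C@H]2[C@@H]1O[Si](C)(C)C(C)(C)C
F6 | step 16 | 8,9-O-dibutylstannylene acetal of triol 23 | C=C(C)[C@@H]1C[C@]2(C)[C@@H](C)[C@H](O)CC[C@H]2[C@H](O[Sn]3(CCCC)CCCC)[C@@H]1O3
F7 | step 16 | hex-2-ynoyl chloride | CCCC#CC(Cl)=O
F8 | step 16 | 9α-mono(hex-2-ynoate) of triol 23 | C=C(C)[C@@H]1C[C@]2(C)[C@@H](C)[C@H](O)CC[C@H]2[C@H](OC(=O)C#CCCC)[C@@H]1O
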